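Numbering: C1 Me-bearing bridgehead, C2–C3–C4 bridge of ring A, C5 second bridgehead, C6 ring-fusion CH, C7 CH2, C8 bridging C=O, C9 CMe2, C10 CH bearing CMe2OH, C11 CH2, C1′ side-chain C=O; ring A = C1-C2-C3-C4-C5-C8, ring B = C1-C7-C6-C5-C8, ring C = C5-C6-C9-C10-C11.
Feature: the enolised 2-acyl-1,3-dione of ring A, C2(OH)=C3[C1′(=O)iPr]–C4(=O), is the opened form of an isoxazole built from C2 (C=N), C3 and C1′ (C–O) and fused to ring A across C2–C3, with C4 left as a ketone.
Key disconnection: C2–C3 (closes ring A) and O–C1′ (closes the isoxazole) by intramolecular nitrile oxide–ynone cycloaddition of a C1 aldoxime onto a C5 4-methylpent-2-ynoyl group; unmasking by N–O cleavage and enaminone hydrolysis.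
Arms and core: C5–C4 by aldol of the ring-fusion enolate with 4-methylpent-2-ynal, then oxidation; C1–C2 by orthoformate addition to the C8=C1 enol silane on the convex face; diquinanone by keteniminium [2+2] on a cyclopentene (anti to the C10 side chain) and one-carbon ring expansion; C10 by Evans allylation, ring C by metathesis.
Order of ring formation: C, cyclobutanone, B (by ring expansion), then A and the isoxazole together.

Key step: step 18

Remark on the mask: an isoxazole made of C2, C3 and C4 would have its 3- and 5-carbons tied together by the three-atom bridge C1–C8–C5, which a planar five-membered aromatic ring cannot span. The dipolarophile is therefore the ynone C5–C4(=O)–C3≡C1′–CH(CH3)2, so that C4 is already the ring ketone and the dipole oxygen ends on C1′.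
Remark on materials: 3,3-dimethylpent-4-enoic acid, (R)-4-benzyl-1,3-oxazolidin-2-one and 3-methylbut-1-yne are taken as purchased.

Step 1
Reactants: 1 3,3-dimethylpent-4-enoic acid; 2 (R)-4-benzyl-1,3-oxazolidin-2-one
Product: 4 (4R)-4-benzyl-3-(3,3-dimethylpent-4-enoyl)-1,3-oxazolidin-2-one, via mixed pivalic anhydride 3 (not isolated)
Conditions: t-BuCOCl, Et3N, THF, −20 °C; then 2, LiCl, −20 °C → rt
Reagents that add atoms: none
Why: N-acylation of the oxazolidinone through the mixed pivalic anhydride (LiCl/Et3N variant) is a standard mild way to the imide and needs no acid chloride.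

Step 2
Reactants: 4; 5 allyl iodide (3-iodoprop-1-ene)
Product: 7 (4R)-4-benzyl-3-[(2R)-3,3-dimethyl-2-(prop-2-en-1-yl)pent-4-enoyl]-1,3-oxazolidin-2-one, via sodium Z-enolate 6 (not isolated)
Conditions: NaN(SiMe3)2, THF, −78 °C; then 5, −78 → −40 °C
Reagents that add atoms: none
Why: Evans asymmetric alkylation, in which the chelated Z-enolate is allylated on the face opposite the benzyl group; with the (R)-auxiliary this sets C10 as R (priorities: acyl carbon > C9 > allyl).

Step 3
Reactants: 7
Product: 8 (4R)-4-benzyl-3-{[(1R)-2,2-dimethylcyclopent-3-en-1-yl]carbonyl}-1,3-oxazolidin-2-one (ring C: C10 C11 C5=C6 C9)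
Conditions: second-generation Grubbs catalyst RuCl2(=CHPh)(H2IMes)(PCy3) (3 mol%), CH2Cl2, 40 °C
Reagents that add atoms: none
Why: Ring-closing metathesis of the 1,6-diene, helped by the gem-dimethyl group, closes ring C with loss of ethene and touches no stereocenter.

Step 4
Reactants: 8
Product: 10 (1R)-2,2-dimethylcyclopent-3-ene-1-carboxylic acid, via lithium peroxycarboxylate 9 (not isolated)
Conditions: LiOH, H2O2, THF/H2O, 0 °C → rt; Na2SO3; then 1 M HCl
Reagents that add atoms: hydrogen peroxide, OO
Why: Evans hydroperoxide cleavage attacks the hindered exocyclic carbonyl selectively, and sulfite reduces the percarboxylate before acidification, so the ring alkene is not epoxidised and C10 is not epimerised.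

Step 5
Reactants: 10
Product: 11 methyl (1R)-2,2-dimethylcyclopent-3-ene-1-carboxylate
Conditions: MeI, K2CO3, DMF, rt
Reagents that add atoms: iodomethane, CI
Why: SN2 O-methylation of the carboxylate, which does not epimerise C10.

Step 6
Reactants: 11
Product: 13 2-[(1R)-2,2-dimethylcyclopent-3-en-1-yl]propan-2-ol, via methyl ketone 12 (not isolated)
Conditions: MeMgBr (3.5 equiv), THF, 0 °C → rt; aq. NH4Cl
Reagents that add atoms: methylmagnesium bromide, C[Mg]Br
Why: Double Grignard addition to the ester through the methyl ketone installs the tertiary carbinol before any ring ketone exists.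

Step 7
Reactants: 13
Product: 14 triethyl({2-[(1R)-2,2-dimethylcyclopent-3-en-1-yl]propan-2-yl}oxy)silane
Conditions: Et3SiOTf, 2,6-lutidine, CH2Cl2, 0 °C → rt
Reagents that add atoms: triethylsilyl trifluoromethanesulfonate, CC[Si](CC)(CC)OS(=O)(=O)C(F)(F)F
Why: Silyl triflate silylation of a hindered tertiary alcohol; the bulky silyl ether protects the carbinol from Tf2O and screens its face of the ring in step 8.

Step 8
Reactants: 14; 15 N,N-dimethylacetamide
Product: 18 2,2-dimethyl-3-[2-(triethylsilyloxy)propan-2-yl]bicyclo[3.2.0]heptan-6-one (C8 ketone on C5; ring-fusion hydrogens cis to the C10 side chain), via keteniminium triflate 16 (not isolated), via cyclobutaniminium triflate 17 (not isolated)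
Conditions: 15 (2.5 equiv), Tf2O, 2,4,6-collidine, ClCH2CH2Cl, −15 °C → reflux; then aq. NaHCO3, rt
Reagents that add atoms: water, O
Why: Ghosez keteniminium–alkene [2+2] cycloaddition and hydrolysis of the iminium salt; the iminium carbon C8 should bond to C5 (remote from the quaternary C9, with charge building at C6) and the reagent should add to the face opposite the C10 side chain, which, itself or through the C9 methyl it pushes into a pseudoaxial position, covers its own face, so that C5 and C6 are set with their hydrogens cis to that side chain.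

Step 9
Reactants: 18
Product: 20 4,4-dimethyl-5-[2-(triethylsilyloxy)propan-2-yl]hexahydropentalen-1(2H)-one (cis-fused diquinanone; C8 ketone; C1 methylene), via α-trimethylsilyl ketone 19 (not isolated)
Conditions: Me3SiCHN2, Me3Al, CH2Cl2, −78 → −20 °C; then K2CO3 (cat.), MeOH, rt
Reagents that add atoms: (trimethylsilyl)diazomethane, C[Si](C)(C)C=[N+]=[N-]
Why: Lewis-acid-promoted diazoalkane ring expansion of the strained cyclobutanone, in which the less substituted carbon C7 migrates and the new carbon C1 is placed between C8 and C7; methanolysis then removes the silyl group.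

Step 10
Reactants: 20
Product: 24 4,4-dimethyl-2-methylidene-5-[2-(triethylsilyloxy)propan-2-yl]hexahydropentalen-1(2H)-one, via lithium enolate 21 (not isolated), via Mannich base 22 (not isolated), via trimethylammonium iodide 23 (not isolated)
Conditions: LiN(iPr)2, THF, −78 °C; CH2=NMe2+ I−, −78 °C → rt; MeI, CH2Cl2, rt; aq. NaHCO3, CH2Cl2, rt
Reagents that add atoms: N,N-dimethylmethyleneiminium iodide, C=[N+](C)C.[I-]
Why: Kinetic deprotonation takes the C1 methylene and not the ring-fusion methine C5–H, and Mannich reaction, quaternisation and elimination (Eschenmoser methylenation) then give the α-methylene ketone.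

Step 11
Reactants: 24
Product: 25 1-(triethylsilyloxy)-2,4,4-trimethyl-5-[2-(triethylsilyloxy)propan-2-yl]-3,3a,4,5,6,6a-hexahydropentalene (enol silane with the C8=C1 double bond)
Conditions: Et3SiH, RhCl(PPh3)3 (1 mol%), toluene, 60 °C
Reagents that add atoms: triethylsilane, CC[SiH](CC)CC
Why: Rhodium-catalysed 1,4-hydrosilylation of the enone (Ojima) gives the enol silane of the 2-methyl ketone with its double bond fixed between C8 and C1, which deprotonation could not guarantee while C5–H is present; prior isomerisation of the alkene into the ring would lead to the same enol silane.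

Step 12
Reactants: 25
Product: 26 2-(dimethoxymethyl)-2,4,4-trimethyl-5-[2-(triethylsilyloxy)propan-2-yl]hexahydropentalen-1(2H)-one (acetal carbon C2 cis to 6a-H; C1 methyl on the concave face)
Conditions: HC(OMe)3, Me3SiOTf (10 mol%), CH2Cl2, −78 °C
Reagents that add atoms: trimethyl orthoformate, COC(OC)OC
Why: Mukaiyama-type (Noyori) addition of the enol silane to the dimethoxycarbenium ion forms C1–C2 and the C1 quaternary centre; the electrophile comes in on the convex face because the concave face is covered by C11 and the endo methyl on C9, which places C2 cis to C5–H.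

Step 13
Reactants: 27 3-methylbut-1-yne
Product: 29 4-methylpent-2-ynal, via lithium acetylide 28 (not isolated)
Conditions: n-BuLi, THF, −40 °C; DMF, −40 °C → rt; inverse quench into aq. KH2PO4, 0 °C
Reagents that add atoms: N,N-dimethylformamide, CN(C)C=O
Why: Formylation of a lithium acetylide with DMF, with a buffered inverse quench that keeps the liberated amine from adding to the ynal.

Step 14
Reactants: 26; 29
Product: 31 2-(dimethoxymethyl)-6a-(1-hydroxy-4-methylpent-2-yn-1-yl)-2,4,4-trimethyl-5-[2-(triethylsilyloxy)propan-2-yl]hexahydropentalen-1(2H)-one (both C4 carbinol epimers), via lithium enolate 30 (not isolated)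
Conditions: LiN(iPr)2, THF, −78 °C; then 29, −78 °C; AcOH, −78 °C
Reagents that add atoms: none
Why: C5–H is now the only enolisable position, and aldol addition of the ring-fusion enolate to the non-enolisable ynal can only occur on the convex face (a trans-fused diquinane is not accessible), which makes C5 quaternary with C4 cis to C2; the cold acidic quench forestalls retro-aldol.

Step 15
Reactants: 31
Product: 32 2-(dimethoxymethyl)-2,4,4-trimethyl-6a-(4-methylpent-2-ynoyl)-5-[2-(triethylsilyloxy)propan-2-yl]hexahydropentalen-1(2H)-one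
Conditions: Dess–Martin periodinane, NaHCO3, CH2Cl2, 0 °C → rt
Reagents that add atoms: none
Why: Dess–Martin oxidation of the propargylic alcohol under buffered, non-basic conditions gives the ynone without retro-aldol or retro-Claisen cleavage, and removes the C4 stereocenter.

Step 16
Reactants: 32
Product: 33 5-(2-hydroxypropan-2-yl)-2,4,4-trimethyl-6a-(4-methylpent-2-ynoyl)-1-oxooctahydropentalene-2-carbaldehyde
Conditions: TsOH·H2O (0.3 equiv), acetone/H2O (10:1), 40 °C
Reagents that add atoms: water, O
Why: Acid-catalysed acetal hydrolysis frees the aldehyde and cleaves the tertiary silyl ether; no position between the three carbonyl groups can enolise and no base is present, so fragmentation is not expected.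

Step 17
Reactants: 33
Product: 34 (E)-oxime of 33 (diquinanone with the aldoxime on C1 and the 4-methylpent-2-ynoyl group on C5; free carbinol)
Conditions: NH2OH·HCl (1.05 equiv), NaOAc, MeOH/H2O, 0 °C
Reagents that add atoms: hydroxylamine hydrochloride, Cl.NO
Why: Oxime condensation at the aldehyde should be much faster at 0 °C than conjugate addition of one equivalent of buffered hydroxylamine to the hindered ynone.

Step 18
Reactants: 34
Product: 37 isoxazole-fused tricycle (ring A fused across C2–C3 to a 3-isopropylisoxazole; C2 is the C=N carbon; C1′ carries the ring oxygen; C4 ketone and C8 ketone retained), via hydroximoyl chloride 35 (not isolated), via nitrile oxide 36 (not isolated)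
Conditions: N-chlorosuccinimide, pyridine (cat.), CHCl3, 0 °C → rt; then CH2Cl2 (to 5 mM), Et3N (syringe pump), 0 °C → rt
Reagents that add atoms: none
Why: Chlorination of the aldoxime and slow dehydrochlorination with Et3N release nitrile oxide 36, which adds in a concerted 1,3-dipolar cycloaddition across C3≡C1′ of the ynone held on the same convex face, C2 bonding to C3 and the oxygen to C1′; the closest known reaction type is the intramolecular nitrile oxide–alkyne cycloaddition that gives ring-fused isoxazoles. Ring A closes as a six-membered carbocycle through the C2–C3 bond in the fused mode (the dipole carbon attacks the alkyne carbon nearer the tether, C4 lying inside the new ring), and the isoxazole closes in the same event through the O–C1′ bond. No stereocenter is formed; C1 and C5 are quaternary, were set in steps 12 and 14, and their cis relationship is what lets the two arms meet. The regiochemistry needed is secured twice: the ynone is polarised so that the dipole oxygen goes to its β-carbon C1′, and the reverse orientation would need a seven-membered ring with the isoxazole bridged across its 3- and 5-positions. The chemoselectivity needed is cycloaddition over furoxan formation, for which the dipole is generated slowly at high dilution. Neither arm can enolise, so Et3N should cause no epimerisation.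

Step 19
Reactants: 37
Product: 38 enaminone (C2 bears NH2; C2=C3; C3 bears the isobutyryl group and the C4 ketone)
Conditions: Mo(CO)6, MeCN/H2O (15:1), 80 °C
Reagents that add atoms: none
Why: Mo(CO)6-mediated reductive cleavage of the isoxazole N–O bond gives the vinylogous amide and leaves the ketones and the carbinol untouched.

Step 20
Reactants: 38
Product: 39 target CNP0267234.2
Conditions: 1 M aq. HCl, THF, 40 °C
Reagents that add atoms: water, O
Why: Acid hydrolysis of the enaminone (addition of water to the protonated vinylogous amide and loss of ammonia) gives the enolised acyl triketone; C1 and C5 are quaternary and C6 and C10 are not enolisable, so no stereocenter is at risk.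

Compound list
1 | 3,3-dimethylpent-4-enoic acid | C=CC(C)(C)CC(=O)O | starting material
2 | (R)-4-benzyl-1,3-oxazolidin-2-one | O=C1N[C@H](Cc2ccccc2)CO1 | starting material
3 | 3,3-dimethylpent-4-enoic pivalic anhydride | C=CC(C)(C)CC(=O)OC(=O)C(C)(C)C | intermediate
4 | (4R)-4-benzyl-3-(3,3-dimethylpent-4-enoyl)-1,3-oxazolidin-2-one | C=CC(C)(C)CC(=O)N1[C@H](Cc2ccccc2)COC1=O | intermediate
5 | allyl iodide | C=CCI | starting material
6 | sodium Z-enolate of 4 | C=CC(C)(C)/C=C(\[O-])N1[C@H](Cc2ccccc2)COC1=O.[Na+] | intermediate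
7 | (4R)-4-benzyl-3-[(2R)-3,3-dimethyl-2-(prop-2-en-1-yl)pent-4-enoyl]-1,3-oxazolidin-2-one | C=CC[C@@H](C(=O)N1[C@H](Cc2ccccc2)COC1=O)C(C)(C)C=C | intermediate
8 | (4R)-4-benzyl-3-{[(1R)-2,2-dimethylcyclopent-3-en-1-yl]carbonyl}-1,3-oxazolidin-2-one | O=C([C@@H]1CC=CC1(C)C)N1[C@H](Cc2ccccc2)COC1=O | intermediate
9 | lithium (1R)-2,2-dimethylcyclopent-3-ene-1-carboperoxoate | [Li+].[O-]OC(=O)[C@@H]1CC=CC1(C)C | intermediate
10 | (1R)-2,2-dimethylcyclopent-3-ene-1-carboxylic acid | OC(=O)[C@@H]1CC=CC1(C)C | intermediate
11 | methyl (1R)-2,2-dimethylcyclopent-3-ene-1-carboxylate | COC(=O)[C@@H]1CC=CC1(C)C | intermediate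
12 | 1-[(1R)-2,2-dimethylcyclopent-3-en-1-yl]ethan-1-one | CC(=O)[C@@H]1CC=CC1(C)C | intermediate
13 | 2-[(1R)-2,2-dimethylcyclopent-3-en-1-yl]propan-2-ol | CC(C)(O)[C@@H]1CC=CC1(C)C | intermediate
14 | triethyl({2-[(1R)-2,2-dimethylcyclopent-3-en-1-yl]propan-2-yl}oxy)silane | CC[Si](CC)(CC)OC(C)(C)[C@@H]1CC=CC1(C)C | intermediate
15 | N,N-dimethylacetamide | CC(=O)N(C)C | starting material
16 | N,N-dimethylketeniminium triflate | C=C=[N+](C)C.[O-]S(=O)(=O)C(F)(F)F | intermediate
17 | cyclobutaniminium triflate of 18 (C8=N+Me2) | C[N+](C)=C1C[C@H]2C(C)(C)[C@H](C(C)(C)O[Si](CC)(CC)CC)C[C@H]21.[O-]S(=O)(=O)C(F)(F)F | intermediate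
18 | 2,2-dimethyl-3-[2-(triethylsilyloxy)propan-2-yl]bicyclo[3.2.0]heptan-6-one, ring-fusion hydrogens cis to the side chain | O=C1C[C@H]2C(C)(C)[C@H](C(C)(C)O[Si](CC)(CC)CC)C[C@H]21 | intermediate
19 | 2-(trimethylsilyl) derivative of 20 (silyl group on C1, either epimer) | O=C1C([Si](C)(C)C)C[C@H]2C(C)(C)[C@H](C(C)(C)O[Si](CC)(CC)CC)C[C@H]21 | intermediate
20 | 4,4-dimethyl-5-[2-(triethylsilyloxy)propan-2-yl]hexahydropentalen-1(2H)-one, 3a-H, 6a-H and side chain all cis | O=C1CC[C@H]2C(C)(C)[C@H](C(C)(C)O[Si](CC)(CC)CC)C[C@H]21 | intermediate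
21 | lithium C8–C1 enolate of 20 | [Li+].[O-]C1=CC[C@H]2C(C)(C)[C@H](C(C)(C)O[Si](CC)(CC)CC)C[C@H]21 | intermediate
22 | 2-[(dimethylamino)methyl] derivative of 20 (Mannich base, either C1 epimer) | CN(C)CC1C[C@H]2C(C)(C)[C@H](C(C)(C)O[Si](CC)(CC)CC)C[C@H]2C1=O | intermediate
23 | trimethylammonium iodide of 22 | C[N+](C)(C)CC1C[C@H]2C(C)(C)[C@H](C(C)(C)O[Si](CC)(CC)CC)C[C@H]2C1=O.[I-] | intermediate
24 | 4,4-dimethyl-2-methylidene-5-[2-(triethylsilyloxy)propan-2-yl]hexahydropentalen-1(2H)-one | C=C1C[C@H]2C(C)(C)[C@H](C(C)(C)O[Si](CC)(CC)CC)C[C@H]2C1=O | intermediate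
25 | 1-(triethylsilyloxy)-2,4,4-trimethyl-5-[2-(triethylsilyloxy)propan-2-yl]-3,3a,4,5,6,6a-hexahydropentalene | CC[Si](CC)(CC)OC1=C(C)C[C@H]2C(C)(C)[C@H](C(C)(C)O[Si](CC)(CC)CC)C[C@H]21 | intermediate
26 | 2-(dimethoxymethyl)-2,4,4-trimethyl-5-[2-(triethylsilyloxy)propan-2-yl]hexahydropentalen-1(2H)-one, acetal carbon cis to 6a-H | COC(OC)[C@]1(C)C[C@H]2C(C)(C)[C@H](C(C)(C)O[Si](CC)(CC)CC)C[C@H]2C1=O | intermediate
27 | 3-methylbut-1-yne | CC(C)C#C | starting material
28 | lithium 3-methylbut-1-yn-1-ide | [Li+].[C-]#CC(C)C | intermediate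
29 | 4-methylpent-2-ynal | CC(C)C#CC=O | intermediate
30 | lithium C8–C5 enolate of 26 | COC(OC)[C@]1(C)C[C@H]2C(C)(C)[C@H](C(C)(C)O[Si](CC)(CC)CC)CC2=C1[O-].[Li+] | intermediate
31 | 6a-(1-hydroxy-4-methylpent-2-yn-1-yl) derivative of 26 (C4 carbinol, both epimers) | COC(OC)[C@]1(C)C[C@H]2C(C)(C)[C@H](C(C)(C)O[Si](CC)(CC)CC)C[C@@]2(C(O)C#CC(C)C)C1=O | intermediate
32 | 6a-(4-methylpent-2-ynoyl) derivative of 26 | COC(OC)[C@]1(C)C[C@H]2C(C)(C)[C@H](C(C)(C)O[Si](CC)(CC)CC)C[C@@]2(C(=O)C#CC(C)C)C1=O | intermediate
33 | 5-(2-hydroxypropan-2-yl)-2,4,4-trimethyl-6a-(4-methylpent-2-ynoyl)-1-oxooctahydropentalene-2-carbaldehyde | O=C[C@]1(C)C[C@H]2C(C)(C)[C@H](C(C)(C)O)C[C@@]2(C(=O)C#CC(C)C)C1=O | intermediate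
34 | (E)-oxime of 33 (key-step precursor) | O/N=C/[C@]1(C)C[C@H]2C(C)(C)[C@H](C(C)(C)O)C[C@@]2(C(=O)C#CC(C)C)C1=O | intermediate
35 | hydroximoyl chloride of 34 | ON=C(Cl)[C@]1(C)C[C@H]2C(C)(C)[C@H](C(C)(C)O)C[C@@]2(C(=O)C#CC(C)C)C1=O | intermediate
36 | nitrile oxide on C1 | [O-][N+]#C[C@]1(C)C[C@H]2C(C)(C)[C@H](C(C)(C)O)C[C@@]2(C(=O)C#CC(C)C)C1=O | intermediate
37 | isoxazole-fused tricycle: 3-isopropylisoxazole fused to ring A across C2–C3, with C4 and C8 ketones and rings B and C as in the target | CC(C)c4onc(c41)[C@]2(C)C[C@H]3C(C)(C)[C@H](C(C)(C)O)C[C@@]3(C1=O)C2=O | intermediate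
38 | enaminone: target skeleton with NH2 in place of the enol OH on C2 | CC(C)C(=O)C1=C(N)[C@]2(C)C[C@H]3C(C)(C)[C@H](C(C)(C)O)C[C@@]3(C1=O)C2=O | intermediate
39 | CNP0267234.2 | CC(C)C(=O)C1=C(O)[C@]2(C)C[C@H]3C(C)(C)[C@H](C(C)(C)O)C[C@@]3(C1=O)C2=O | target

Total step count: 20. Longest linear sequence: 19 steps (steps 1–12 and 14–20; step 13 is a one-step side branch).

Steps most likely to fail

1. Step 18. Bimolecular dimerisation of the nitrile oxide to the furoxan, or attack of the dipole on a carbonyl group, may outrun a ring closure that must bend both arms toward each other over C8. The fallback sets out from aldehyde 33 and comes back at target 39; it closes ring A through the same C2–C3 bond by an intramolecular Claisen (Dieckmann-type) acylation instead of a cycloaddition. Pinnick oxidation (NaClO2, NaH2PO4, 2-methylbut-2-ene, t-BuOH/H2O, 0 °C) would give the β-keto acid F1, which is kept cold and esterified at once with Me3SiCHN2 to the methyl ester F2. Conjugate addition of pyrrolidine to the ynone (THF, 0 °C) would give the enaminone F3, and aqueous acetic acid would hydrolyse it to the β-diketone F4. KOtBu (3 equiv, THF, 0 °C, acidic work-up) should then acylate C3 of the diketone enolate with the C2 ester and give 39 directly.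

2. Step 8. Self-condensation of the unsubstituted keteniminium salt may compete with its slow addition to the hindered cyclopentene, and part of the addition may occur with the reversed orientation (C8 on C6). The fallback sets out from imide 4 and comes back at enol silane 25; it makes the cycloaddition intramolecular, so that the tether fixes C8 on C5.
 - Evans titanium-enolate Michael addition of 4 to tert-butyl acrylate (TiCl4, iPr2NEt, CH2Cl2, 0 °C) would give the Michael adduct F5 with C10 set as in step 2.
 - LiOH/H2O2 would give the acid F6, MeI/K2CO3 the mixed diester F7, CF3CO2H the mono-acid F8, and Me2NH·HCl with a carbodiimide the amide ester F9.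
 - Tf2O and 2,4,6-collidine in refluxing ClCH2CH2Cl, then aqueous NaHCO3, should give the cyclobutanone ester F10; its diastereomer with the ester cis to the ring-fusion hydrogens is separated by chromatography and not epimerised.
 - The chemistry of steps 9–11 would then give the diquinanone ester F11, the α-methylene ketone F12 and the enol silane ester F13.
 - MeMgBr, with the enol silane masking the ketone, would give the carbinol F14, and Et3SiOTf/2,6-lutidine returns 25.

3. Step 17. Conjugate addition of hydroxylamine to the ynone, followed by ring closure to an isoxazoline or isoxazole, may compete with oxime formation at the hindered aldehyde. The fallback sets out from aldol 31 and comes back at isoxazole 37; it makes the oxime before the ynone exists and oxidises the carbinol after the cycloaddition. TsOH·H2O in wet acetone would convert 31 into the hydroxy aldehyde F15 (in equilibrium with its lactol), and NH2OH·HCl/NaOAc would give the oxime F16. N-chlorosuccinimide, then Et3N at high dilution, should give the isoxazolyl carbinol F17 by cycloaddition onto the unactivated alkyne, with the orientation fixed by the tether alone. Dess–Martin periodinane then oxidises the C4 carbinol to 37.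

Further compounds
F1 | step 18 | 5-(2-hydroxypropan-2-yl)-2,4,4-trimethyl-6a-(4-methylpent-2-ynoyl)-1-oxooctahydropentalene-2-carboxylic acid | OC(=O)[C@]1(C)C[C@H]2C(C)(C)[C@H](C(C)(C)O)C[C@@]2(C(=O)C#CC(C)C)C1=O
F2 | step 18 | methyl ester of F1 | COC(=O)[C@]1(C)C[C@H]2C(C)(C)[C@H](C(C)(C)O)C[C@@]2(C(=O)C#CC(C)C)C1=O
F3 | step 18 | pyrrolidine enaminone of F2 (6a-[4-methyl-3-(pyrrolidin-1-yl)pent-2-enoyl]) | COC(=O)[C@]1(C)C[C@H]2C(C)(C)[C@H](C(C)(C)O)C[C@@]2(C(=O)C=C(C(C)C)N3CCCC3)C1=O
F4 | step 18 | β-diketone ester (6a-(4-methyl-3-oxopentanoyl)) | COC(=O)[C@]1(C)C[C@H]2C(C)(C)[C@H](C(C)(C)O)C[C@@]2(C(=O)CC(=O)C(C)C)C1=O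
F5 | step 8 | tert-butyl (4R)-4-{[(4R)-4-benzyl-2-oxo-1,3-oxazolidin-3-yl]carbonyl}-5,5-dimethylhept-6-enoate | C=CC(C)(C)[C@@H](CCC(=O)OC(C)(C)C)C(=O)N1[C@H](Cc2ccccc2)COC1=O
F6 | step 8 | (2R)-2-(3-tert-butoxy-3-oxopropyl)-3,3-dimethylpent-4-enoic acid | C=CC(C)(C)[C@@H](CCC(=O)OC(C)(C)C)C(=O)O
F7 | step 8 | 5-tert-butyl 1-methyl (2R)-2-(2-methylbut-3-en-2-yl)pentanedioate | C=CC(C)(C)[C@@H](CCC(=O)OC(C)(C)C)C(=O)OC
F8 | step 8 | (4R)-4-(methoxycarbonyl)-5,5-dimethylhept-6-enoic acid | C=CC(C)(C)[C@@H](CCC(=O)O)C(=O)OC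
F9 | step 8 | methyl (2R)-2-[3-(dimethylamino)-3-oxopropyl]-3,3-dimethylpent-4-enoate | C=CC(C)(C)[C@@H](CCC(=O)N(C)C)C(=O)OC
F10 | step 8 | methyl 2,2-dimethyl-6-oxobicyclo[3.2.0]heptane-3-carboxylate, ester cis to the ring-fusion hydrogens | O=C1C[C@H]2C(C)(C)[C@H](C(=O)OC)C[C@H]21
F11 | step 8 | methyl 1,1-dimethyl-4-oxooctahydropentalene-2-carboxylate | O=C1CC[C@H]2C(C)(C)[C@H](C(=O)OC)C[C@H]21
F12 | step 8 | methyl 1,1-dimethyl-5-methylidene-4-oxooctahydropentalene-2-carboxylate | C=C1C[C@H]2C(C)(C)[C@H](C(=O)OC)C[C@H]2C1=O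
F13 | step 8 | methyl 1,1,5-trimethyl-4-(triethylsilyloxy)-1,2,3,3a,6,6a-hexahydropentalene-2-carboxylate | CC[Si](CC)(CC)OC1=C(C)C[C@H]2C(C)(C)[C@H](C(=O)OC)C[C@H]21
F14 | step 8 | 2-[1,1,5-trimethyl-4-(triethylsilyloxy)-1,2,3,3a,6,6a-hexahydropentalen-2-yl]propan-2-ol | CC[Si](CC)(CC)OC1=C(C)C[C@H]2C(C)(C)[C@H](C(C)(C)O)C[C@H]21
F15 | step 17 | 6a-(1-hydroxy-4-methylpent-2-yn-1-yl)-5-(2-hydroxypropan-2-yl)-2,4,4-trimethyl-1-oxooctahydropentalene-2-carbaldehyde | O=C[C@]1(C)C[C@H]2C(C)(C)[C@H](C(C)(C)O)C[C@@]2(C(O)C#CC(C)C)C1=O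
F16 | step 17 | (E)-oxime of F15 | O/N=C/[C@]1(C)C[C@H]2C(C)(C)[C@H](C(C)(C)O)C[C@@]2(C(O)C#CC(C)C)C1=O
F17 | step 17 | C4 carbinol of isoxazole 37 | CC(C)c4onc(c41)[C@]2(C)C[C@H]3C(C)(C)[C@H](C(C)(C)O)C[C@@]3(C1O)C2=O
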